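**Retrosynthetic overview**
1. Target ⇐ late esterification of the C3 alcohol with angelic acid (Z geometry carried in), then release of the C15 acid (allyl ester) and the C18 alcohol (TBS ether).
2. The 13E enoate ⇐ Horner–Wadsworth–Emmons olefination of a C13 methyl ketone on the finished decalin.
3. Key step: ring A (C4–C5 bond) and then ring B (C10–C9 bond) are closed in one flask from an acyclic C18 keto-epoxide by a Cp2TiCl radical cascade, which ends by loss of a C17 hydrogen to give the C8 methylidene.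
4. This replaces the usual decalin-first plan (a Wieland–Miescher-type ketone with C4, C8 and C9 elaborated one at a time) and the Lewis-acid cation–olefin closure, which does not place the exocyclic alkene.
5. All five stereocentres follow from one Sharpless epoxidation (D-tartrate) of the (E)-allylic alcohol made by SeO2 oxidation of (E,E)-farnesylacetone (farnesyl bromide + acetylacetone).

Assumption: ring positions are given in labdane numbering (C3 carbinol carbon, C4 quaternary carbon with CH3 and CH2O, C8 methylidene carbon, C9 bears the side chain, C13=C14–C15 is the enoic acid), and 1, 2, 9 and 11 are bought.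

**Step 1**
Reactants: 1 (2E,6E)-farnesyl bromide [(2E,6E)-1-bromo-3,7,11-trimethyldodeca-2,6,10-triene]; 2 pentane-2,4-dione (acetylacetone)
Product: 4 (5E,9E)-farnesylacetone [(5E,9E)-6,10,14-trimethylpentadeca-5,9,13-trien-2-one], via 3-[(2E,6E)-farnesyl]pentane-2,4-dione 3 (not isolated)
Conditions: K2CO3, EtOH, reflux, 16 h
Reagents that add atoms: none
Why: SN2 C-alkylation of the acetylacetone enolate by the primary allylic bromide (both E alkenes untouched) is followed in the same pot by carbonate/ethanol retro-Claisen deacetylation of the 1,3-diketone, the classical alkylation–deacylation route to methyl ketones, and no stereocentre is formed.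

**Step 2**
Reactants: 4 (5E,9E)-farnesylacetone
Product: 5 (5E,9E,13E)-15-hydroxy-6,10,14-trimethylpentadeca-5,9,13-trien-2-one
Conditions: SeO2 (10 mol%), salicylic acid (10 mol%), t-BuOOH (3 equiv), CH2Cl2, rt, stopped at about 60% conversion, 4 recycled
Reagents that add atoms: tert-butyl hydroperoxide, CC(C)(C)OO
Why: Sharpless–Umbreit allylic oxidation (SeO2 ene reaction then [2,3]-sigmatropic shift, SeO2 turned over by t-BuOOH) attacks the terminal, most electron-rich and least hindered trisubstituted alkene at its E-methyl group, giving the (13E)-allylic alcohol whose CH2OH later becomes the equatorial C18.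

**Step 3**
Reactants: 5 (5E,9E,13E)-15-hydroxy-6,10,14-trimethylpentadeca-5,9,13-trien-2-one
Product: 6 (5E,9E)-12-[(2R,3R)-3-(hydroxymethyl)-3-methyloxiran-2-yl]-6,10-dimethyldodeca-5,9-dien-2-one
Conditions: Ti(OiPr)4 (10 mol%), D-(−)-diethyl tartrate (12 mol%), t-BuOOH (2 equiv, anhydrous), 4 Å MS, CH2Cl2, −20 °C
Reagents that add atoms: tert-butyl hydroperoxide, CC(C)(C)OO
Why: Katsuki–Sharpless asymmetric epoxidation touches only the allylic-alcohol alkene, and the D-(−)-tartrate catalyst gives the (2R,3R)-epoxide (about 90–95% ee expected), whose CH carbon is the future C3 (R).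

**Step 4**
Reactants: 6 (5E,9E)-12-[(2R,3R)-3-(hydroxymethyl)-3-methyloxiran-2-yl]-6,10-dimethyldodeca-5,9-dien-2-one
Product: 7 (5E,9E)-12-[(2R,3R)-3-{[tert-butyl(dimethyl)silyl]oxymethyl}-3-methyloxiran-2-yl]-6,10-dimethyldodeca-5,9-dien-2-one
Conditions: TBSCl (1.2 equiv), imidazole (2 equiv), DMF, 0 °C to rt
Reagents that add atoms: tert-butyldimethylsilyl chloride, CC(C)(C)[Si](C)(C)Cl
Why: Imidazole-mediated silylation of the primary alcohol masks O18 so that it neither binds titanium in the cascade nor competes in the later acylation, and the stereocentres are untouched.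

**Step 5**
Reactants: 7 (5E,9E)-12-[(2R,3R)-3-{[tert-butyl(dimethyl)silyl]oxymethyl}-3-methyloxiran-2-yl]-6,10-dimethyldodeca-5,9-dien-2-one
Product: 8 4-[(1R,4aS,5S,6R,8aS)-5-{[tert-butyl(dimethyl)silyl]oxymethyl}-6-hydroxy-5,8a-dimethyl-2-methylidenedecahydronaphthalen-1-yl]butan-2-one
Conditions: Cp2TiCl2 (2.5 equiv), Mn dust (8 equiv), THF (degassed, 0.01 M), rt, 7 added over 2 h; then cold 1 M HCl wash
Reagents that add atoms: none
Why: Nugent–RajanBabu homolysis of the epoxide by Cp2TiCl gives the tertiary C4 radical with C3–O intact, which undergoes a 6-endo/6-endo radical polyene cyclisation through a chair–chair transition state (C3–O and the bulkier CH2OTBS equatorial, the E alkenes enforcing the trans ring fusion and the equatorial C9 chain) so that C4, C5, C10 and C9 are set relative to C3, after which the C8 radical is intercepted by a second Cp2TiCl and loses a C17 hydrogen to give the exocyclic alkene while the unactivated ketone is left alone by trivalent titanium.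

**Step 6**
Reactants: 8 4-[(1R,4aS,5S,6R,8aS)-5-{[tert-butyl(dimethyl)silyl]oxymethyl}-6-hydroxy-5,8a-dimethyl-2-methylidenedecahydronaphthalen-1-yl]butan-2-one; 9 allyl (diethoxyphosphoryl)acetate
Product: 10 allyl (2E)-5-[(1R,4aS,5S,6R,8aS)-5-{[tert-butyl(dimethyl)silyl]oxymethyl}-6-hydroxy-5,8a-dimethyl-2-methylidenedecahydronaphthalen-1-yl]-3-methylpent-2-enoate
Conditions: 9 (2.0 equiv), NaH (1.9 equiv), THF, 0 °C to 50 °C
Reagents that add atoms: none
Why: Horner–Wadsworth–Emmons olefination of the methyl ketone by the sodium phosphonate (kept in excess over NaH so that the C3–OH stays protonated) places the ester trans to the larger CH2 substituent (13E, about 5:1 expected, the 13Z isomer being removed on AgNO3-impregnated silica).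

**Step 7**
Reactants: 10 allyl (2E)-5-[(1R,4aS,5S,6R,8aS)-5-{[tert-butyl(dimethyl)silyl]oxymethyl}-6-hydroxy-5,8a-dimethyl-2-methylidenedecahydronaphthalen-1-yl]-3-methylpent-2-enoate; 11 angelic acid [(2Z)-2-methylbut-2-enoic acid]
Product: 13 allyl (2E)-5-[(1R,4aS,5S,6R,8aS)-5-{[tert-butyl(dimethyl)silyl]oxymethyl}-5,8a-dimethyl-6-{[(2Z)-2-methylbut-2-enoyl]oxy}-2-methylidenedecahydronaphthalen-1-yl]-3-methylpent-2-enoate, via angelic 2,4,6-trichlorobenzoic anhydride 12 (not isolated)
Conditions: 11 (3 equiv), 2,4,6-trichlorobenzoyl chloride (3 equiv), Et3N (6 equiv), toluene, rt, 2 h; then 10, 80 °C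
Reagents that add atoms: none
Why: Yamaguchi-type esterification in which the neopentylic C3–OH attacks the mixed anhydride at the unhindered angeloyl carbonyl, and because no nucleophilic catalyst such as DMAP is present the addition–elimination pathway that turns angelate (Z) into tiglate (E) is avoided, while C3 keeps its configuration since its C–O bond is not touched.

**Step 8**
Reactants: 13 allyl (2E)-5-[(1R,4aS,5S,6R,8aS)-5-{[tert-butyl(dimethyl)silyl]oxymethyl}-5,8a-dimethyl-6-{[(2Z)-2-methylbut-2-enoyl]oxy}-2-methylidenedecahydronaphthalen-1-yl]-3-methylpent-2-enoate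
Product: 14 (2E)-5-[(1R,4aS,5S,6R,8aS)-5-{[tert-butyl(dimethyl)silyl]oxymethyl}-5,8a-dimethyl-6-{[(2Z)-2-methylbut-2-enoyl]oxy}-2-methylidenedecahydronaphthalen-1-yl]-3-methylpent-2-enoic acid
Conditions: Pd(PPh3)4 (5 mol%), morpholine (5 equiv), THF, rt; then aq. citric acid
Reagents that add atoms: none
Why: Tsuji–Trost deallylation in which zerovalent palladium ionises the allyl ester to a π-allyl complex that morpholine captures, releasing the acid under neutral conditions that spare the angelate, the silyl ether and both alkenes.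

**Step 9**
Reactants: 14 (2E)-5-[(1R,4aS,5S,6R,8aS)-5-{[tert-butyl(dimethyl)silyl]oxymethyl}-5,8a-dimethyl-6-{[(2Z)-2-methylbut-2-enoyl]oxy}-2-methylidenedecahydronaphthalen-1-yl]-3-methylpent-2-enoic acid
Product: 15 (2E)-5-[(1R,4aS,5S,6R,8aS)-5-(hydroxymethyl)-5,8a-dimethyl-6-{[(2Z)-2-methylbut-2-enoyl]oxy}-2-methylidenedecahydronaphthalen-1-yl]-3-methylpent-2-enoic acid (CNP0420226.2)
Conditions: HF·pyridine, pyridine, THF, 0 °C to rt
Reagents that add atoms: none
Why: Fluoride-driven Si–O cleavage in a buffered, mildly acidic medium generates no free alkoxide next to the C3 ester, so no 3-O to 18-O acyl shift, no Z to E isomerisation and no migration of the exocyclic alkene is expected.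

**Compound list**
1 | (2E,6E)-farnesyl bromide | CC(C)=CCC/C(C)=C/CC/C(C)=C/CBr | starting material
2 | pentane-2,4-dione (acetylacetone) | CC(=O)CC(C)=O | starting material
3 | 3-[(2E,6E)-farnesyl]pentane-2,4-dione | CC(C)=CCC/C(C)=C/CC/C(C)=C/CC(C(C)=O)C(C)=O | intermediate (not isolated)
4 | (5E,9E)-farnesylacetone | CC(C)=CCC/C(C)=C/CC/C(C)=C/CCC(C)=O | intermediate
5 | (5E,9E,13E)-15-hydroxy-6,10,14-trimethylpentadeca-5,9,13-trien-2-one | OC/C(C)=C/CC/C(C)=C/CC/C(C)=C/CCC(C)=O | intermediate
6 | (5E,9E)-12-[(2R,3R)-3-(hydroxymethyl)-3-methyloxiran-2-yl]-6,10-dimethyldodeca-5,9-dien-2-one | OC[C@@]1(C)O[C@@H]1CC/C(C)=C/CC/C(C)=C/CCC(C)=O | intermediate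
7 | TBS ether of 6 | CC(C)(C)[Si](C)(C)OC[C@@]1(C)O[C@@H]1CC/C(C)=C/CC/C(C)=C/CCC(C)=O | intermediate
8 | 4-[(1R,4aS,5S,6R,8aS)-5-(TBSO-methyl)-6-hydroxy-5,8a-dimethyl-2-methylidenedecahydronaphthalen-1-yl]butan-2-one | C=C1CC[C@H]2[C@@](C)(CC[C@@H](O)[C@]2(C)CO[Si](C)(C)C(C)(C)C)[C@@H]1CCC(C)=O | intermediate
9 | allyl (diethoxyphosphoryl)acetate | C=CCOC(=O)CP(=O)(OCC)OCC | starting material
10 | allyl (2E)-enoate of the bicyclic 3-ol (18-OTBS) | C=C1CC[C@H]2[C@@](C)(CC[C@@H](O)[C@]2(C)CO[Si](C)(C)C(C)(C)C)[C@@H]1CC/C(C)=C/C(=O)OCC=C | intermediate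
11 | angelic acid [(2Z)-2-methylbut-2-enoic acid] | C/C=C(/C)C(=O)O | starting material
12 | (2Z)-2-methylbut-2-enoic 2,4,6-trichlorobenzoic anhydride | C/C=C(/C)C(=O)OC(=O)c1c(Cl)cc(Cl)cc1Cl | intermediate (not isolated)
13 | 3-O-angeloyl allyl ester (18-OTBS) | C=C1CC[C@H]2[C@@](C)(CC[C@@H](OC(=O)/C(C)=C\C)[C@]2(C)CO[Si](C)(C)C(C)(C)C)[C@@H]1CC/C(C)=C/C(=O)OCC=C | intermediate
14 | 3-O-angeloyl acid (18-OTBS) | C=C1CC[C@H]2[C@@](C)(CC[C@@H](OC(=O)/C(C)=C\C)[C@]2(C)CO[Si](C)(C)C(C)(C)C)[C@@H]1CC/C(C)=C/C(=O)O | intermediate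
15 | (2E)-5-[(1R,4aS,5S,6R,8aS)-5-(hydroxymethyl)-5,8a-dimethyl-6-{[(2Z)-2-methylbut-2-enoyl]oxy}-2-methylidenedecahydronaphthalen-1-yl]-3-methylpent-2-enoic acid | C=C1CC[C@H]2[C@@](C)(CC[C@@H](OC(=O)/C(C)=C\C)[C@]2(C)CO)[C@@H]1CC/C(C)=C/C(=O)O | target

**Totals**
Total steps: 9. Longest linear sequence: 9 steps (from 1).

**Three steps most likely to fail**

Step 5 (radical cascade). The C4 radical is planar, so the CH3/CH2OTBS arrangement rests only on the equatorial preference of the larger group and may be modest. The ketone could also capture the C8 radical, and endocyclic alkene isomers or uncyclised allylic alcohol may form. The fallback leaves the radical manifold for the cationic one, where the epoxide opens with inversion at C4 (the E-CH2OTBS group is forced equatorial) and the ketone is used as the terminator. It sets out from 7: BF3·OEt2 in CH2Cl2 at −78 °C closes both rings and the ketone oxygen captures the C8 cation anti to the new C9–C10 bond, giving the tricyclic enol ether F1. Oxalic acid in wet THF hydrolyses it to the 8-hydroxy-13-ketone F2. Olefination with 9 and NaH as in step 6 gives the 8-hydroxy enoate F3. The secondary C3–OH alone is acylated under the step 7 conditions to give the 8-hydroxy angelate F4. SOCl2 in pyridine/CH2Cl2 at −78 to −30 °C then eliminates the equatorial tertiary chlorosulfite, for which only the C17 methyl hydrogens are anti-periplanar, and the route is rejoined at 13.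

Step 7 (angeloylation). The C3–OH is neopentylic, and forcing the acyl transfer risks Z to E leakage to the tiglate. The fallback builds the Z alkene on the substrate instead of transferring it. It sets out from 10: esterification with 2-[bis(2,2,2-trifluoroethoxy)phosphoryl]propanoic acid (DCC, DMAP, CH2Cl2) gives the phosphonopropanoate ester F5. Still–Gennari olefination (KN(SiMe3)2, 18-crown-6, THF, −78 °C, then acetaldehyde) then forms the (Z)-2-methylbut-2-enoate directly, coming back to the route at 13.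

Step 2 (SeO2 oxidation). Yield is limited by competing oxidation of the internal alkenes and over-oxidation to the enal. The fallback functionalises the terminus stepwise. It sets out from 4: NBS in aqueous THF at 0 °C gives the terminal bromohydrin F6. K2CO3 in MeOH closes it to the racemic terminal epoxide F7. HIO4·2H2O in THF/Et2O cleaves this to the trisnor keto aldehyde F8. Wittig reaction with 2-(triphenylphosphoranylidene)propanal (toluene, 80 °C) gives the (E)-keto enal F9. NaBH4 (0.3 equiv) in EtOH/CH2Cl2 at −78 °C reduces the aldehyde in the presence of the methyl ketone and returns to the route at 5.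

**Further compounds**
F1 | step 5 | tricyclic enol ether: O bridges C8 and C13, C12=C13, C8–O equatorial and C17 methyl axial, 3-OH, 18-OTBS (isomer of 7) | C[C@]13CC[C@H]2[C@@](C)(CC[C@@H](O)[C@]2(C)CO[Si](C)(C)C(C)(C)C)[C@@H]1CC=C(C)O3
F2 | step 5 | 8-hydroxy-13-ketone: 8 with water added across C8=C17 (tertiary OH equatorial) | C[C@]1(O)CC[C@H]2[C@@](C)(CC[C@@H](O)[C@]2(C)CO[Si](C)(C)C(C)(C)C)[C@@H]1CCC(C)=O
F3 | step 5 | 8-hydroxy enoate: 10 with water added across C8=C17 | C[C@]1(O)CC[C@H]2[C@@](C)(CC[C@@H](O)[C@]2(C)CO[Si](C)(C)C(C)(C)C)[C@@H]1CC/C(C)=C/C(=O)OCC=C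
F4 | step 5 | 8-hydroxy angelate: 13 with water added across C8=C17 | C[C@]1(O)CC[C@H]2[C@@](C)(CC[C@@H](OC(=O)/C(C)=C\C)[C@]2(C)CO[Si](C)(C)C(C)(C)C)[C@@H]1CC/C(C)=C/C(=O)OCC=C
F5 | step 7 | phosphonopropanoate ester: 10 acylated at O3 by 2-[bis(2,2,2-trifluoroethoxy)phosphoryl]propanoic acid (both epimers at the new CH) | C=C1CC[C@H]2[C@@](C)(CC[C@@H](OC(=O)C(C)P(=O)(OCC(F)(F)F)OCC(F)(F)F)[C@]2(C)CO[Si](C)(C)C(C)(C)C)[C@@H]1CC/C(C)=C/C(=O)OCC=C
F6 | step 2 | (5E,9E)-13-bromo-14-hydroxy-6,10,14-trimethylpentadeca-5,9-dien-2-one (racemic) | CC(C)(O)C(Br)CC/C(C)=C/CC/C(C)=C/CCC(C)=O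
F7 | step 2 | (5E,9E)-12-(3,3-dimethyloxiran-2-yl)-6,10-dimethyldodeca-5,9-dien-2-one (racemic) | CC1(C)OC1CC/C(C)=C/CC/C(C)=C/CCC(C)=O
F8 | step 2 | (4E,8E)-4,8-dimethyl-12-oxotrideca-4,8-dienal | O=CCC/C(C)=C/CC/C(C)=C/CCC(C)=O
F9 | step 2 | (2E,6E,10E)-2,6,10-trimethyl-14-oxopentadeca-2,6,10-trienal | O=C/C(C)=C/CC/C(C)=C/CC/C(C)=C/CCC(C)=O
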